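**Retrosynthetic overview**
1. The target, (2S)-2-(2,2-dimethyl-2H-chromen-6-yl)-7-hydroxy-6,8-bis(3-methylbut-2-en-1-yl)-2,3-dihydro-4H-chromen-4-one, comes from its O7 silyl ether by desilylation; ring C of that ether is closed last, through the C2–C3 bond.
2. The (2S)-flavanone core comes from a racemic 2-aryl-4-methylidene-4H-1,3-benzodioxin by a catalytic, stereoconvergent Petasis–Ferrier-type 1,3-O-to-C rearrangement, which trades the 1,3-dioxin ring for the pyran-4-one ring C.
3. Enabling feature: C2 carries O1 and is benzylic to ring B, whose chromene oxygen sits para to it, so C2 ionises to a planar, doubly stabilised aryloxycarbenium ion. C3 is alpha to the C4 carbonyl, whose oxygen can serve as the temporary second acetal oxygen (O3 of the dioxin) and leaves as the enol that attacks C2.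
4. The enol acetal comes from carbonyl methylenation of a 1,3-benzodioxin-4-one, itself the acetal union of a 3,5-diprenyl-2,4-dihydroxybenzoic acid (ring A) with 2,2-dimethyl-2H-chromene-6-carbaldehyde (ring B).
5. Ring order: pyran ring of the chromene (propargyl Claisen/electrocyclisation), prenyl groups on ring A (double allyl Claisen, then cross-metathesis), temporary dioxinone ring, finally ring C.

Key step: step 10

Assumption: the sense of induction of the chiral acid in step 10 cannot be predicted from first principles; the route is written for the enantiomer of the acid that favours the (2S)-product.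

**Step 1**
Reactants: 1 4-hydroxybenzaldehyde
Product: 2 4-[(2-methylbut-3-yn-2-yl)oxy]benzaldehyde
Conditions: 3-chloro-3-methylbut-1-yne, K2CO3, KI (cat.), CuI (cat.), acetone, 60 °C
Reagents that add atoms: 3-chloro-3-methylbut-1-yne, C#CC(C)(C)Cl
Why: Copper-assisted O-alkylation of the phenoxide by the tertiary propargylic chloride (standard aryl 1,1-dimethylpropargyl ether synthesis), to which the aldehyde is inert.

**Step 2**
Reactants: 2 4-[(2-methylbut-3-yn-2-yl)oxy]benzaldehyde
Product: 3 2,2-dimethyl-2H-chromene-6-carbaldehyde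
Conditions: N,N-diethylaniline, 190 °C
Reagents that add atoms: none
Why: Aromatic propargyl Claisen rearrangement followed by enolisation, 1,5-hydrogen shift and oxa-6π electrocyclisation builds the 2,2-dimethyl-2H-pyran ring, and the two ortho positions are equivalent, so one chromene should result.

**Step 3**
Reactants: 4 methyl 2,4-dihydroxybenzoate
Product: 5 methyl 2,4-bis(prop-2-en-1-yloxy)benzoate
Conditions: allyl bromide, K2CO3, DMF, 60 °C
Reagents that add atoms: allyl bromide, C=CCBr
Why: Williamson O-allylation of both phenols, with DMF and heat chosen so that the hydrogen-bonded C2 hydroxyl is alkylated as well.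

**Step 4**
Reactants: 5 methyl 2,4-bis(prop-2-en-1-yloxy)benzoate
Product: 7 methyl 2,4-dihydroxy-3,5-di(prop-2-en-1-yl)benzoate, via mono-rearranged allyl ether 6 (not isolated)
Conditions: N,N-diethylaniline, 200 °C, sealed tube, argon
Reagents that add atoms: none
Why: Double aromatic Claisen rearrangement in which C1 is blocked by the ester, so C3 and C5 are the only positions that can keep an allyl group (an ether whose ortho positions are both occupied moves on to the para position by Claisen–Cope), and every order of migration should end at the same 3,5-diallyl product.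

**Step 5**
Reactants: 7 methyl 2,4-dihydroxy-3,5-di(prop-2-en-1-yl)benzoate
Product: 8 methyl 2,4-dihydroxy-3,5-bis(3-methylbut-2-en-1-yl)benzoate
Conditions: 2-methylbut-2-ene (large excess), second-generation Grubbs catalyst RuCl2(=CHPh)(H2IMes)(PCy3) (5 mol %), CH2Cl2, 40 °C, sealed tube
Reagents that add atoms: 2-methylbut-2-ene, CC=C(C)C
Why: Olefin cross-metathesis of the two terminal allyl groups with excess 2-methylbut-2-ene should turn each into a prenyl group with loss of propene, free phenols and the ester being tolerated by the ruthenium carbene.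

**Step 6**
Reactants: 8 methyl 2,4-dihydroxy-3,5-bis(3-methylbut-2-en-1-yl)benzoate
Product: 9 2,4-dihydroxy-3,5-bis(3-methylbut-2-en-1-yl)benzoic acid
Conditions: NaOH (aq.), MeOH, 65 °C, argon; then 1 M HCl to pH 3, 0 °C
Reagents that add atoms: sodium hydroxide, [Na+].[OH-]
Why: Saponification of the salicylate ester under argon, with cold and brief acidification so that the prenylphenol neither cyclises to a chroman nor decarboxylates.

**Step 7**
Reactants: 9 2,4-dihydroxy-3,5-bis(3-methylbut-2-en-1-yl)benzoic acid; 3 2,2-dimethyl-2H-chromene-6-carbaldehyde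
Product: 12 rac-2-(2,2-dimethyl-2H-chromen-6-yl)-7-hydroxy-6,8-bis(3-methylbut-2-en-1-yl)-4H-1,3-benzodioxin-4-one, via tris(trimethylsilyl) derivative 10 (not isolated), via O-trimethylsilyl benzodioxinone 11 (not isolated)
Conditions: HMDS, TMSCl (cat.), CH2Cl2, rt, then evaporation; 3, TMSOTf (0.2 equiv), CH2Cl2, −78 to −40 °C; pyridine, aq. NaHCO3, silica gel
Reagents that add atoms: none
Why: TMSOTf-catalysed silyl-transfer acetalisation of a hydroxy acid, in which the silyl ester and the ortho silyl ether condense with the aldehyde with loss of hexamethyldisiloxane; the six-membered acylal is the only ring that can close, the racemic C2 centre is of no consequence because step 10 erases it, and the labile aryl O–SiMe3 group at O7 should fall off on work-up.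

**Step 8**
Reactants: 12 rac-2-(2,2-dimethyl-2H-chromen-6-yl)-7-hydroxy-6,8-bis(3-methylbut-2-en-1-yl)-4H-1,3-benzodioxin-4-one
Product: 13 rac-7-{[tert-butyl(dimethyl)silyl]oxy}-2-(2,2-dimethyl-2H-chromen-6-yl)-6,8-bis(3-methylbut-2-en-1-yl)-4H-1,3-benzodioxin-4-one
Conditions: TBSCl, imidazole, DMF, rt
Reagents that add atoms: tert-butyldimethylsilyl chloride, CC(C)(C)[Si](C)(C)Cl
Why: Standard silylation of the only free phenol (a vinylogous acid para to the carbonyl), under conditions in which imidazole should not open the acylal.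

**Step 9**
Reactants: 13 rac-7-{[tert-butyl(dimethyl)silyl]oxy}-2-(2,2-dimethyl-2H-chromen-6-yl)-6,8-bis(3-methylbut-2-en-1-yl)-4H-1,3-benzodioxin-4-one
Product: 14 rac-tert-butyl{[2-(2,2-dimethyl-2H-chromen-6-yl)-4-methylidene-6,8-bis(3-methylbut-2-en-1-yl)-4H-1,3-benzodioxin-7-yl]oxy}dimethylsilane
Conditions: Cp2TiMe2, toluene/THF, 65 °C, dark; filtration through basic alumina (pentane/Et3N)
Reagents that add atoms: dimethyltitanocene Cp2TiMe2, [CH3-].[CH3-].[Ti+4].c1cc[cH-]c1.c1cc[cH-]c1
Why: Petasis methylenation, in which the thermally released titanium methylidene converts the lactone carbonyl into the exocyclic enol ether through an oxatitanacyclobutane; the reagent is not Lewis acidic, so the acylal, the silyl ether and the alkenes should survive.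

**Step 10**
Reactants: 14 rac-tert-butyl{[2-(2,2-dimethyl-2H-chromen-6-yl)-4-methylidene-6,8-bis(3-methylbut-2-en-1-yl)-4H-1,3-benzodioxin-7-yl]oxy}dimethylsilane
Product: 15 (2S)-7-{[tert-butyl(dimethyl)silyl]oxy}-2-(2,2-dimethyl-2H-chromen-6-yl)-6,8-bis(3-methylbut-2-en-1-yl)-2,3-dihydro-4H-chromen-4-one
Conditions: the appropriate enantiomer of TRIP [3,3'-bis(2,4,6-triisopropylphenyl)-1,1'-binaphthyl-2,2'-diyl hydrogen phosphate] (10 mol %), 4 Å molecular sieves, toluene, −20 °C
Reagents that add atoms: none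
Why: Proposed new method: the chiral phosphoric acid protonates the enol acetal and the C2–O3 bond of either enantiomer of 14 opens to one and the same contact ion pair, a planar O1=C2 aryloxycarbenium ion (stabilised by O1 and by the para oxygen of ring B) that stays tethered through ring A to the enol of the C4 methyl ketone and is paired with the chiral phosphate. The enol carbon C3 then adds to C2 in a 6-(enolendo)-endo-trig closure of ring C (a half-chair transition state like that of a Prins or oxa-Pictet–Spengler cyclisation), which forms the C2–C3 bond irreversibly as the ketone and returns the proton to the catalyst. The closest known reactions are the aluminium-promoted Petasis–Ferrier rearrangement of 4-methylene-1,3-dioxanes to tetrahydropyran-4-ones and the chiral phosphoric acid-catalysed aza-Petasis–Ferrier rearrangement of racemic hemiaminal vinyl ethers; the benzo-fused all-oxygen substrate and an enantioselective version of it are without precedent. The only new stereocentre, C2, is controlled by the catalyst alone: the phosphate hydrogen-bonds the enol O–H and screens one face of the cation, and because ionisation erases the configuration of racemic 14 the step is stereoconvergent. It needs C- over O-recombination, secured because O-attack merely regenerates 14 while C-attack is an irreversible sink, and it needs the enol to outrun the C8 prenyl alkene as nucleophile, which its far higher nucleophilicity and its generation inside the ion pair should ensure. The silyl ether at O7 keeps the phenol from adding to the enol ether.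

**Step 11**
Reactants: 15 (2S)-7-{[tert-butyl(dimethyl)silyl]oxy}-2-(2,2-dimethyl-2H-chromen-6-yl)-6,8-bis(3-methylbut-2-en-1-yl)-2,3-dihydro-4H-chromen-4-one
Product: 16 (2S)-2-(2,2-dimethyl-2H-chromen-6-yl)-7-hydroxy-6,8-bis(3-methylbut-2-en-1-yl)-2,3-dihydro-4H-chromen-4-one (the target flavanone)
Conditions: TBAF, AcOH (1:1), THF, 0 °C
Reagents that add atoms: none
Why: Fluoride cleavage of the aryl silyl ether, buffered with acetic acid so that the medium stays non-basic and the flavanone cannot racemise through retro-oxa-Michael ring opening.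

**Compound list**
1 | 4-hydroxybenzaldehyde | O=Cc1ccc(O)cc1 | starting material
2 | 4-[(2-methylbut-3-yn-2-yl)oxy]benzaldehyde | O=Cc1ccc(OC(C)(C)C#C)cc1 | intermediate
3 | 2,2-dimethyl-2H-chromene-6-carbaldehyde | O=Cc1ccc2c(c1)C=CC(C)(C)O2 | intermediate
4 | methyl 2,4-dihydroxybenzoate | COC(=O)c1ccc(O)cc1O | starting material
5 | methyl 2,4-bis(prop-2-en-1-yloxy)benzoate | COC(=O)c1ccc(OCC=C)cc1OCC=C | intermediate
6 | methyl 2-hydroxy-3-(prop-2-en-1-yl)-4-(prop-2-en-1-yloxy)benzoate (mono-rearranged allyl ether) | COC(=O)c1ccc(OCC=C)c(CC=C)c1O | intermediate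
7 | methyl 2,4-dihydroxy-3,5-di(prop-2-en-1-yl)benzoate | COC(=O)c1cc(CC=C)c(O)c(CC=C)c1O | intermediate
8 | methyl 2,4-dihydroxy-3,5-bis(3-methylbut-2-en-1-yl)benzoate | COC(=O)c1cc(CC=C(C)C)c(O)c(CC=C(C)C)c1O | intermediate
9 | 2,4-dihydroxy-3,5-bis(3-methylbut-2-en-1-yl)benzoic acid | OC(=O)c1cc(CC=C(C)C)c(O)c(CC=C(C)C)c1O | intermediate
10 | trimethylsilyl 3,5-bis(3-methylbut-2-en-1-yl)-2,4-bis(trimethylsilyloxy)benzoate | C[Si](C)(C)OC(=O)c1cc(CC=C(C)C)c(O[Si](C)(C)C)c(CC=C(C)C)c1O[Si](C)(C)C | intermediate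
11 | rac-2-(2,2-dimethyl-2H-chromen-6-yl)-6,8-bis(3-methylbut-2-en-1-yl)-7-(trimethylsilyloxy)-4H-1,3-benzodioxin-4-one | O=C1OC(c2ccc3c(c2)C=CC(C)(C)O3)Oc2c(CC=C(C)C)c(O[Si](C)(C)C)c(CC=C(C)C)cc12 | intermediate
12 | rac-2-(2,2-dimethyl-2H-chromen-6-yl)-7-hydroxy-6,8-bis(3-methylbut-2-en-1-yl)-4H-1,3-benzodioxin-4-one | O=C1OC(c2ccc3c(c2)C=CC(C)(C)O3)Oc2c(CC=C(C)C)c(O)c(CC=C(C)C)cc12 | intermediate
13 | rac-7-{[tert-butyl(dimethyl)silyl]oxy}-2-(2,2-dimethyl-2H-chromen-6-yl)-6,8-bis(3-methylbut-2-en-1-yl)-4H-1,3-benzodioxin-4-one | O=C1OC(c2ccc3c(c2)C=CC(C)(C)O3)Oc2c(CC=C(C)C)c(O[Si](C)(C)C(C)(C)C)c(CC=C(C)C)cc12 | intermediate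
14 | rac-tert-butyl{[2-(2,2-dimethyl-2H-chromen-6-yl)-4-methylidene-6,8-bis(3-methylbut-2-en-1-yl)-4H-1,3-benzodioxin-7-yl]oxy}dimethylsilane | C=C1OC(c2ccc3c(c2)C=CC(C)(C)O3)Oc2c(CC=C(C)C)c(O[Si](C)(C)C(C)(C)C)c(CC=C(C)C)cc12 | intermediate
15 | (2S)-7-{[tert-butyl(dimethyl)silyl]oxy}-2-(2,2-dimethyl-2H-chromen-6-yl)-6,8-bis(3-methylbut-2-en-1-yl)-2,3-dihydro-4H-chromen-4-one | CC(C)=CCc1cc2c(c(CC=C(C)C)c1O[Si](C)(C)C(C)(C)C)O[C@H](c1ccc3c(c1)C=CC(C)(C)O3)CC2=O | intermediate
16 | (2S)-2-(2,2-dimethyl-2H-chromen-6-yl)-7-hydroxy-6,8-bis(3-methylbut-2-en-1-yl)-2,3-dihydro-4H-chromen-4-one (the target flavanone) | CC(C)=CCc1cc2c(c(CC=C(C)C)c1O)O[C@H](c1ccc3c(c1)C=CC(C)(C)O3)CC2=O | target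

**Step count and risks**
Total: 11 steps. Longest linear sequence: 9 steps (steps 3 to 11, from methyl 2,4-dihydroxybenzoate); the aldehyde 3 is made in 2 steps and joins at step 7.

Step 10 (proposed new method). What may go wrong: loose ion pairing, so that the enol adds to both faces of the cation and the enantiomeric purity is low; capture of the cation by the C8 prenyl double bond; hydrolytic fragmentation by traces of water. The fallback uses known chemistry, sets out from 14 and comes back to the route at 16. Enol acetal 14 is deliberately hydrolysed (PPTS, wet THF) to the ketone 1-[4-{[tert-butyl(dimethyl)silyl]oxy}-2-hydroxy-3,5-bis(3-methylbut-2-en-1-yl)phenyl]ethan-1-one F1 and recovered aldehyde 3. Claisen–Schmidt condensation of the two (KOH, EtOH/H2O, which also removes the silyl group) should give (E)-1-[2,4-dihydroxy-3,5-bis(3-methylbut-2-en-1-yl)phenyl]-3-(2,2-dimethyl-2H-chromen-6-yl)prop-2-en-1-one F2. NaOAc in refluxing EtOH closes it by oxa-Michael addition to the racemic flavanone rac-2-(2,2-dimethyl-2H-chromen-6-yl)-7-hydroxy-6,8-bis(3-methylbut-2-en-1-yl)-2,3-dihydro-4H-chromen-4-one F3. Kinetic resolution by asymmetric transfer hydrogenation (RuCl(p-cymene)(TsDPEN) of the enantiomeric series that reduces the (2R)-ketone faster, HCO2H/Et3N, stopped near half conversion) should leave 16 and convert the other enantiomer into the cis-alcohol (2R,4R)-2-(2,2-dimethyl-2H-chromen-6-yl)-6,8-bis(3-methylbut-2-en-1-yl)-3,4-dihydro-2H-chromene-4,7-diol F4, which is removed by chromatography.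

Step 9. What may go wrong: slow attack of the titanium methylidene on the hindered, electron-rich acylal carbonyl at a temperature the acetal centre tolerates, or ionisation of the enol acetal on titanium residues, with uncontrolled rearrangement or hydrolysis during isolation. The fallback sets out from 13 and comes back at 15. The acylal 13 is used as an activated ester and opened with HC≡CMgBr (THF, −78 to 0 °C) to the ynone 1-[4-{[tert-butyl(dimethyl)silyl]oxy}-2-hydroxy-3,5-bis(3-methylbut-2-en-1-yl)phenyl]prop-2-yn-1-one F5; the liberated aldehyde consumes a second equivalent of the Grignard reagent. Base-mediated 6-endo-dig oxa-Michael closure (K2CO3, acetone) should give the chromone 7-{[tert-butyl(dimethyl)silyl]oxy}-6,8-bis(3-methylbut-2-en-1-yl)-4H-chromen-4-one F6. Rhodium-catalysed asymmetric 1,4-addition then installs ring B and C2 in one step, giving 15. Its partner is (2,2-dimethyl-2H-chromen-6-yl)boronic acid F7, made from commercial 6-bromo-2,2-dimethyl-2H-chromene (n-BuLi, B(OiPr)3, then aqueous acid). The catalyst is [RhCl(C2H4)2]2 with a chiral diene ligand of the enantiomeric series that gives the (2S)-product, and aqueous KOH (cat.) in toluene at room temperature.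

Step 7. What may go wrong: slow ring closure at the crowded silyl ether oxygen between the prenyl group and the silyl ester, so that the activated aldehyde or the transient aryloxycarbenium ion is captured by the neighbouring prenyl double bond instead. The fallback sets out from 7 and comes back at 13; it makes the acetal union before the trisubstituted alkenes exist. Ester 7 is saponified to 2,4-dihydroxy-3,5-di(prop-2-en-1-yl)benzoic acid F8. This is silylated to trimethylsilyl 3,5-di(prop-2-en-1-yl)-2,4-bis(trimethylsilyloxy)benzoate F9 and condensed with 3 under the conditions of step 7 to rac-2-(2,2-dimethyl-2H-chromen-6-yl)-6,8-di(prop-2-en-1-yl)-7-(trimethylsilyloxy)-4H-1,3-benzodioxin-4-one F10. Work-up gives rac-2-(2,2-dimethyl-2H-chromen-6-yl)-7-hydroxy-6,8-di(prop-2-en-1-yl)-4H-1,3-benzodioxin-4-one F11. Silylation (TBSCl, imidazole) gives rac-7-{[tert-butyl(dimethyl)silyl]oxy}-2-(2,2-dimethyl-2H-chromen-6-yl)-6,8-di(prop-2-en-1-yl)-4H-1,3-benzodioxin-4-one F12. Cross-metathesis with 2-methylbut-2-ene (second-generation Grubbs catalyst RuCl2(=CHPh)(H2IMes)(PCy3)) then converts both allyl groups into prenyl groups to give 13; the internal chromene double bond, flanked by a quaternary carbon, should not take part.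

**Further compounds**
F1 | step 10 | 1-[4-{[tert-butyl(dimethyl)silyl]oxy}-2-hydroxy-3,5-bis(3-methylbut-2-en-1-yl)phenyl]ethan-1-one | CC(=O)c1cc(CC=C(C)C)c(O[Si](C)(C)C(C)(C)C)c(CC=C(C)C)c1O
F2 | step 10 | (E)-1-[2,4-dihydroxy-3,5-bis(3-methylbut-2-en-1-yl)phenyl]-3-(2,2-dimethyl-2H-chromen-6-yl)prop-2-en-1-one | CC(C)=CCc1cc(C(=O)/C=C/c2ccc3c(c2)C=CC(C)(C)O3)c(O)c(CC=C(C)C)c1O
F3 | step 10 | rac-2-(2,2-dimethyl-2H-chromen-6-yl)-7-hydroxy-6,8-bis(3-methylbut-2-en-1-yl)-2,3-dihydro-4H-chromen-4-one | CC(C)=CCc1cc2c(c(CC=C(C)C)c1O)OC(c1ccc3c(c1)C=CC(C)(C)O3)CC2=O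
F4 | step 10 | (2R,4R)-2-(2,2-dimethyl-2H-chromen-6-yl)-6,8-bis(3-methylbut-2-en-1-yl)-3,4-dihydro-2H-chromene-4,7-diol | CC(C)=CCc1cc2c(c(CC=C(C)C)c1O)O[C@@H](c1ccc3c(c1)C=CC(C)(C)O3)C[C@H]2O
F5 | step 9 | 1-[4-{[tert-butyl(dimethyl)silyl]oxy}-2-hydroxy-3,5-bis(3-methylbut-2-en-1-yl)phenyl]prop-2-yn-1-one | C#CC(=O)c1cc(CC=C(C)C)c(O[Si](C)(C)C(C)(C)C)c(CC=C(C)C)c1O
F6 | step 9 | 7-{[tert-butyl(dimethyl)silyl]oxy}-6,8-bis(3-methylbut-2-en-1-yl)-4H-chromen-4-one | O=c1ccoc2c(CC=C(C)C)c(O[Si](C)(C)C(C)(C)C)c(CC=C(C)C)cc12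
F7 | step 9 | (2,2-dimethyl-2H-chromen-6-yl)boronic acid | OB(O)c1ccc2c(c1)C=CC(C)(C)O2
F8 | step 7 | 2,4-dihydroxy-3,5-di(prop-2-en-1-yl)benzoic acid | OC(=O)c1cc(CC=C)c(O)c(CC=C)c1O
F9 | step 7 | trimethylsilyl 3,5-di(prop-2-en-1-yl)-2,4-bis(trimethylsilyloxy)benzoate | C[Si](C)(C)OC(=O)c1cc(CC=C)c(O[Si](C)(C)C)c(CC=C)c1O[Si](C)(C)C
F10 | step 7 | rac-2-(2,2-dimethyl-2H-chromen-6-yl)-6,8-di(prop-2-en-1-yl)-7-(trimethylsilyloxy)-4H-1,3-benzodioxin-4-one | O=C1OC(c2ccc3c(c2)C=CC(C)(C)O3)Oc2c(CC=C)c(O[Si](C)(C)C)c(CC=C)cc12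
F11 | step 7 | rac-2-(2,2-dimethyl-2H-chromen-6-yl)-7-hydroxy-6,8-di(prop-2-en-1-yl)-4H-1,3-benzodioxin-4-one | O=C1OC(c2ccc3c(c2)C=CC(C)(C)O3)Oc2c(CC=C)c(O)c(CC=C)cc12
F12 | step 7 | rac-7-{[tert-butyl(dimethyl)silyl]oxy}-2-(2,2-dimethyl-2H-chromen-6-yl)-6,8-di(prop-2-en-1-yl)-4H-1,3-benzodioxin-4-one | O=C1OC(c2ccc3c(c2)C=CC(C)(C)O3)Oc2c(CC=C)c(O[Si](C)(C)C(C)(C)C)c(CC=C)cc12
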